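- Keep the temperature constant and let time be the axis. What is asked is 1 minus the fraction of starting material left, x, so reckon x and count whatever is missing as reacted.

in all of them: starting material 0.95 M

|  | partner | scavenger | protic impurity | remark | time |
|---|---|---|---|---|---|
| spring | 1.1 equiv | 0.53 equiv | 0.019 M | run made earlier |  |
| dawn | 1.1 equiv | 0.57 equiv | 0.019 M | run made earlier |  |
| noon | 1.1 equiv | 0.48 equiv | 0.019 M | run made earlier |  |
| west | 1.10 equiv | 0.500 equiv | 0.0190 M |  | 1.0 h |
| north-east | 1.10 equiv | 0.650 equiv | 0.0190 M |  | 1.0 h |

| run | time / min | starting material / % | product / % |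
|---|---|---|---|
| spring | 5.00 | 69.0 | 20.3 |
| spring | 10.0 | 56.1 | 37.7 |
| spring | 15.0 | 45.0 | 48.7 |
| spring | 30.0 | 25.6 | 66.3 |
| spring | 60.0 | 13.7 | 77.8 |
| dawn | 12.0 | 53.1 | 42.1 |
| dawn | 25.0 | 30.1 | 58.5 |
| dawn | 40.0 | 20.2 | 69.7 |
| dawn | 50.0 | 17.0 | 76.3 |
| dawn | 60.0 | 13.6 | 78.5 |
| noon | 5.00 | 70.5 | 20.7 |
| noon | 15.0 | 44.0 | 47.3 |
| noon | 30.0 | 24.3 | 63.8 |
| noon | 40.0 | 18.6 | 70.6 |
| noon | 60.0 | 13.4 | 78.2 |

(standard deviation of a reading: 1 percentage point)

- what has gone from starting material into another species counts as reacted, even if it can come back

- part of the starting material that has reacted at the end, west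
- part of the starting material that has reacted at the end, north-east
- what raising the equivalents of scavenger from its lowest to its highest value here does to the part of the starting material that has reacted (changes below 5 percentage points count as none) (it rises / it falls / no change)

- Take the partner surplus s as its equivalents minus 1, here 0.100, so that c(partner) follows x + s in units of the charged c(starting material).
- Assume one partner is used per starting material. Then ln[(x + s)/(x(1 + s))] grows as k·c(starting material)·s·t.
- The three runs leave a mean of 13.6% at 60.0 min, which gives the apparent second-order constant, the slope of that logarithm per unit of c(starting material)·s, 0.0802 L mol⁻¹ min⁻¹.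
- Check it on dawn: at 25.0 min it gives x = 30.2%, and the reading is 30.1%.
- First instants: the reckoned opening half-life, with c(partner) as charged, is 8.27 min. In spring at 5.00 min, 10.7% is already in neither measured species.
- Middle: in spring at 30.0 min, x reads 25.6%, and the rate reckoned from that reading is 8.29% of its opening value.
- End: the reckoned half-life at 60.0 min is 0.644 h, longer than at the opening.
- Across the scavenger charges, the final readings spread over 0.3 percentage points against a scatter of 1 point. Commit to 86.4% reacted for both west and north-east, though 0.650 equiv lies beyond the runs.
- The forecast gives 86.5% for west, 86.5% for north-east and no change, since “the three runs overlay within the 1-point scatter”.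
- The simulation gives 87.2% for west and 86.1% for north-east, a change of −1.1 points, so no change.

    starting material + protic impurity → quenched substrate (k = 93.0 L mol⁻¹ min⁻¹)
    starting material + released group ⇌ idle adduct, settled at all times (K = 3.00 L mol⁻¹)
    intermediate → product (k = 1.20 min⁻¹)
    scavenger + released group → scavenged by-product (k = 4.80 L mol⁻¹ min⁻¹)
    starting material + partner → intermediate + released group (k = 0.0640 L mol⁻¹ min⁻¹)

- In west, the reckoned end half-life of 0.644 h stands beside 0.59 h for the step from starting material and partner. Now carry 0.0802 L mol⁻¹ min⁻¹ to the neighbouring flask, which is west with 0.440 equiv of partner. The surplus turns negative, −0.560, partner becomes the limiting reagent, and the same logarithm gives x = 58.0% at 1.0 h. The neighbouring flask keeps 8.48% of its partner charge, with 42.8% of the starting material reacted and 57% left.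

The numbers in the tables are simulated for an exercise; the scatter is artificial.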